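Retrosynthesis (carotenoid numbering: ring C1–C6, chain C7–C15 then C15'–C10'): the chain is cut at C11'=C12' and C11=C12 (two Wittig reactions on the symmetric C10 dialdehyde C12–C12'), then at C7=C8 (Horner–Wadsworth–Emmons reaction with a C5 phosphonate that brings C8–C11 and the C9 methyl), and last at the ring bond C1–C6.
Enabling feature: the only ring is a cyclohexane in which the gem-dimethyl carbon C1 is bonded to the tertiary carbinol C6 (bearing C7), next to the methyl carbinol C5. Opening C1–C6 leaves C7–C6–C5(CH3)–C4–C3–C2–C1(CH3)2, the geraniol skeleton, whose prenyl end can give a tertiary C1 radical and whose oxidised allylic end can provide a C6 ketone to receive it.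
Forward: geraniol is taken to an acyclic (R)-α-silyloxy ketone, the ring is closed in a single radical step, the C7 arm is turned into an aldehyde and extended to a C15 phosphonium salt, and this is joined to a C12 aldehyde carrying a masked C10' aldehyde.
Stereochemistry: C5 comes from a Sharpless epoxidation followed by invertive opening at the tertiary epoxide carbon; C6 is set relative to C5 in the chair transition state of the ring closure; the seven E alkenes come from stabilised-reagent olefinations and the all-E dialdehyde.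

Key step: step 6

Assumption: the dialdehyde 16, the phosphonate 11 and the ylide 17 are taken as purchasable; in the acyclic compounds 5–7 the octene carbons C7, C6, C3, C2 and C1 correspond to carotenoid C1, C2, C5, C6 and C7.

Step 1
Reactants: 1 geraniol
Product: 2 [(2S,3S)-3-methyl-3-(4-methylpent-3-en-1-yl)oxiran-2-yl]methanol
Conditions: Ti(OiPr)4 (5 mol%), L-(+)-diethyl tartrate (7.5 mol%), t-BuOOH, 4 Å MS, CH2Cl2, −20 °C
Reagents that add atoms: tert-butyl hydroperoxide, CC(C)(C)OO
Why: Sharpless asymmetric epoxidation: the allylic hydroxyl binds the titanium tartrate peroxide complex, so only the 2,3-alkene reacts and L-(+)-tartrate should deliver oxygen to the face that gives the (2S,3S)-epoxide, which fixes the configuration later found at C5.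

Step 2
Reactants: 2 [(2S,3S)-3-methyl-3-(4-methylpent-3-en-1-yl)oxiran-2-yl]methanol; 3 4-methoxybenzyl chloride
Product: 4 (2S,3S)-3-{[(4-methoxybenzyl)oxy]methyl}-2-methyl-2-(4-methylpent-3-en-1-yl)oxirane
Conditions: NaH, Bu4NI (cat.), THF/DMF, 0 °C → rt
Reagents that add atoms: 4-methoxybenzyl chloride (compound 3), COc1ccc(CCl)cc1
Why: Williamson ether synthesis on the primary alkoxide under aprotic conditions, where the trisubstituted 2,3-epoxide is the favoured Payne isomer and is not opened; no stereocentre is touched.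

Step 3
Reactants: 4 (2S,3S)-3-{[(4-methoxybenzyl)oxy]methyl}-2-methyl-2-(4-methylpent-3-en-1-yl)oxirane
Product: 5 (2S,3R)-1-[(4-methoxybenzyl)oxy]-3,7-dimethyloct-6-ene-2,3-diol
Conditions: HClO4 (5 mol%), THF/H2O 3:1, 0 °C → rt
Reagents that add atoms: water, O
Why: Acid-catalysed epoxide hydrolysis of borderline SN2 type: water attacks the protonated epoxide at the tertiary carbon (C2 is deactivated by the neighbouring ether oxygen) from the rear, so C3 is inverted to R while C2 keeps its oxygen, and the cold dilute acid should spare the PMB ether and the remote alkene.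

Step 4
Reactants: 5 (2S,3R)-1-[(4-methoxybenzyl)oxy]-3,7-dimethyloct-6-ene-2,3-diol
Product: 6 (3R)-3-hydroxy-1-[(4-methoxybenzyl)oxy]-3,7-dimethyloct-6-en-2-one
Conditions: (COCl)2, DMSO, CH2Cl2, −78 °C; Et3N, −78 → 0 °C
Reagents that add atoms: none
Why: Swern oxidation: only the secondary hydroxyl carries a carbinol hydrogen, activated DMSO does not cleave the 1,2-diol, and the fully substituted C3 cannot epimerise.

Step 5
Reactants: 6 (3R)-3-hydroxy-1-[(4-methoxybenzyl)oxy]-3,7-dimethyloct-6-en-2-one
Product: 7 (3R)-1-[(4-methoxybenzyl)oxy]-3,7-dimethyl-3-[(triethylsilyl)oxy]oct-6-en-2-one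
Conditions: Et3SiOTf, 2,6-lutidine, CH2Cl2, −78 → 0 °C
Reagents that add atoms: triethylsilyl trifluoromethanesulfonate, CC[Si](CC)(CC)OS(=O)(=O)C(F)(F)F
Why: Silylation of a tertiary alcohol with a silyl triflate and a hindered pyridine base; at low temperature O-silylation should outrun silyl enol ether formation at the ketone.

Step 6
Reactants: 7 (3R)-1-[(4-methoxybenzyl)oxy]-3,7-dimethyl-3-[(triethylsilyl)oxy]oct-6-en-2-one
Product: 8 (1S,2R)-1-{[(4-methoxybenzyl)oxy]methyl}-2,6,6-trimethyl-2-[(triethylsilyl)oxy]cyclohexan-1-ol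
Conditions: Fe(acac)3 (1 equiv), PhSiH3 (2.5 equiv), degassed EtOH, 60 °C, Ar
Reagents that add atoms: none
Why: Fe(acac)3 and PhSiH3 in ethanol generate an iron hydride that hands a hydrogen atom to the CH end of the trisubstituted alkene (carotenoid C2), the resulting tertiary C1 radical attacks the C6 carbonyl carbon, and the alkoxy radical so formed is reduced by divalent iron and protonated by the solvent, which shuts off the reverse fragmentation. The reaction type is the known iron-hydride hydrogen-atom-transfer reductive cyclisation of alkenyl ketones to tertiary cycloalkanols, used here on a more congested pair of carbons. The cyclohexane closes by a 6-exo-trig addition to the C=O group through a chair-like transition state. The new stereocentre C6 is set by the existing C5 centre: the C5 methyl sits equatorial to avoid a syn-axial clash with a C1 methyl, the C5–OSiEt3 bond is therefore axial, and the carbonyl oxygen takes the axial position anti to it so that the two C–O dipoles oppose each other, which places the CH2OPMB arm equatorial and gives the trans-diol relationship. The step needs the hydrogen atom to go to the alkene and not to the ketone, the radical to add at carbon in the 6-exo sense, and one face of the ketone to be preferred; the electron-rich alkene, the nucleophilic tertiary radical facing an α-oxygenated (more electrophilic) ketone, and the bulky non-chelating silyl ether are what should secure these.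

Step 7
Reactants: 8 (1S,2R)-1-{[(4-methoxybenzyl)oxy]methyl}-2,6,6-trimethyl-2-[(triethylsilyl)oxy]cyclohexan-1-ol
Product: 9 (1S,2R)-1-(hydroxymethyl)-2,6,6-trimethyl-2-[(triethylsilyl)oxy]cyclohexan-1-ol
Conditions: DDQ, CH2Cl2/pH 7 phosphate buffer 10:1, 0 °C → rt
Reagents that add atoms: none
Why: Oxidative cleavage of a 4-methoxybenzyl ether by DDQ (hydride abstraction, then hydrolysis of the oxocarbenium ion by water), chemoselective because 8 has no alkene left and neither the silyl ether nor the tertiary alcohol is oxidised; the aqueous buffer should prevent capture of the cation by the C6 hydroxyl as a benzylidene acetal.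

Step 8
Reactants: 9 (1S,2R)-1-(hydroxymethyl)-2,6,6-trimethyl-2-[(triethylsilyl)oxy]cyclohexan-1-ol
Product: 10 (1R,2R)-1-hydroxy-2,6,6-trimethyl-2-[(triethylsilyl)oxy]cyclohexane-1-carbaldehyde
Conditions: (COCl)2, DMSO, CH2Cl2, −78 °C; Et3N, −78 → −20 °C
Reagents that add atoms: none
Why: Swern oxidation of the neopentyl-type primary alcohol to the aldehyde; the tertiary hydroxyl cannot be oxidised, and the cold, non-aqueous, weakly basic conditions should avoid glycol cleavage and acyloin-type ring expansion of the α-hydroxy aldehyde.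

Step 9
Reactants: 10 (1R,2R)-1-hydroxy-2,6,6-trimethyl-2-[(triethylsilyl)oxy]cyclohexane-1-carbaldehyde; 11 ethyl (2E)-4-(diethoxyphosphoryl)-3-methylbut-2-enoate
Product: 12 ethyl (2E,4E)-5-{(1R,2R)-1-hydroxy-2,6,6-trimethyl-2-[(triethylsilyl)oxy]cyclohexyl}-3-methylpenta-2,4-dienoate
Conditions: 11 (1.5 equiv), LiN(SiMe3)2, THF/DMPU, −78 °C; then 10, −78 °C → rt
Reagents that add atoms: none
Why: Horner–Wadsworth–Emmons olefination with a vinylogous phosphonoacetate: the delocalised anion reacts at the carbon next to phosphorus, the new C7=C8 bond should form E and the C9=C10 bond mainly E (a minor 9Z isomer would be separated), and the stabilised anion is too weak a base to deprotonate the tertiary C6 hydroxyl.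

Step 10
Reactants: 12 ethyl (2E,4E)-5-{(1R,2R)-1-hydroxy-2,6,6-trimethyl-2-[(triethylsilyl)oxy]cyclohexyl}-3-methylpenta-2,4-dienoate
Product: 13 (2E,4E)-5-{(1R,2R)-1-hydroxy-2,6,6-trimethyl-2-[(triethylsilyl)oxy]cyclohexyl}-3-methylpenta-2,4-dien-1-ol
Conditions: iBu2AlH (3.5 equiv), CH2Cl2, −78 → 0 °C; aq. potassium sodium tartrate
Reagents that add atoms: none
Why: DIBAL reduction of a conjugated ester to the allylic alcohol in the 1,2 sense; the first equivalent of hydride is consumed by the C6 hydroxyl, and the silyl ether and the diene are left alone.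

Step 11
Reactants: 13 (2E,4E)-5-{(1R,2R)-1-hydroxy-2,6,6-trimethyl-2-[(triethylsilyl)oxy]cyclohexyl}-3-methylpenta-2,4-dien-1-ol
Product: 15 [(2E,4E)-5-{(1R,2R)-1-hydroxy-2,6,6-trimethyl-2-[(triethylsilyl)oxy]cyclohexyl}-3-methylpenta-2,4-dien-1-yl]triphenylphosphonium bromide, via allylic bromide 14 (not isolated)
Conditions: CBr4, PPh3, 2,6-lutidine (0.3 equiv), CH2Cl2, −20 °C; then PPh3, CH2Cl2/EtOAc, rt
Reagents that add atoms: carbon tetrabromide, BrC(Br)(Br)Br; triphenylphosphine, c1ccc(cc1)P(c1ccccc1)c1ccccc1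
Why: Appel bromination of the primary dienylic alcohol under neutral conditions (the hindered tertiary hydroxyl should not react at low temperature), followed in the same flask by SN2 quaternisation of triphenylphosphine by the reactive allylic bromide, which avoids handling that bromide.

Step 12
Reactants: 16 (2E,4E,6E)-2,7-dimethylocta-2,4,6-trienedial; 17 N-methoxy-N-methyl-2-(triphenyl-λ5-phosphanylidene)acetamide
Product: 18 (2E,4E,6E,8E)-N-methoxy-N,4,9-trimethyl-10-oxodeca-2,4,6,8-tetraenamide
Conditions: 16 (2.5 equiv), toluene, 80 °C, slow addition of 17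
Reagents that add atoms: none
Why: Wittig olefination with a carbonyl-stabilised ylide, which should give the E-enamide; with the symmetric dialdehyde in excess the reaction should stop after one formyl group, and unreacted 16 is recovered.

Step 13
Reactants: 15 [(2E,4E)-5-{(1R,2R)-1-hydroxy-2,6,6-trimethyl-2-[(triethylsilyl)oxy]cyclohexyl}-3-methylpenta-2,4-dien-1-yl]triphenylphosphonium bromide; 18 (2E,4E,6E,8E)-N-methoxy-N,4,9-trimethyl-10-oxodeca-2,4,6,8-tetraenamide
Product: 19 (2E,4E,6E,8E,10E,12E,14E)-15-{(1R,2R)-1-hydroxy-2,6,6-trimethyl-2-[(triethylsilyl)oxy]cyclohexyl}-N-methoxy-N,4,9,13-trimethylpentadeca-2,4,6,8,10,12,14-heptaenamide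
Conditions: NaOMe, CH2Cl2/MeOH, 0 °C → rt; then EtOAc, reflux (11Z → 11E)
Reagents that add atoms: none
Why: Wittig olefination of the allylic ylide from 15 with the α-methyl enal of 18, the classical C15 plus polyene-aldehyde union of carotenoid synthesis; the new C11=C12 bond should be mainly E, the sterically hindered 11Z isomer should revert to E on warming, and methoxide leaves the Weinreb amide, the silyl ether and the tertiary hydroxyl untouched.

Step 14
Reactants: 19 (2E,4E,6E,8E,10E,12E,14E)-15-{(1R,2R)-1-hydroxy-2,6,6-trimethyl-2-[(triethylsilyl)oxy]cyclohexyl}-N-methoxy-N,4,9,13-trimethylpentadeca-2,4,6,8,10,12,14-heptaenamide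
Product: 20 (2E,4E,6E,8E,10E,12E,14E)-15-[(1R,2R)-1,2-dihydroxy-2,6,6-trimethylcyclohexyl]-N-methoxy-N,4,9,13-trimethylpentadeca-2,4,6,8,10,12,14-heptaenamide
Conditions: Bu4NF, AcOH, THF, 0 °C → rt
Reagents that add atoms: none
Why: Fluoride-induced cleavage of the silyl ether, driven by the strong Si–F bond; acetic acid buffers the medium so that no free alkoxide, which could trigger a retro-aldol-type ring opening, builds up next to the polyene.

Step 15
Reactants: 20 (2E,4E,6E,8E,10E,12E,14E)-15-[(1R,2R)-1,2-dihydroxy-2,6,6-trimethylcyclohexyl]-N-methoxy-N,4,9,13-trimethylpentadeca-2,4,6,8,10,12,14-heptaenamide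
Product: 21 (2E,4E,6E,8E,10E,12E,14E)-15-[(1R,2R)-1,2-dihydroxy-2,6,6-trimethylcyclohexyl]-4,9,13-trimethylpentadeca-2,4,6,8,10,12,14-heptaenal, the target
Conditions: iBu2AlH (4 equiv), THF, −78 °C; aq. potassium sodium tartrate
Reagents that add atoms: none
Why: DIBAL reduction of a Weinreb amide: the chelated tetrahedral aluminium intermediate resists further hydride and collapses to the aldehyde only on neutral aqueous work-up, so the polyene geometry and the acid-sensitive tertiary allylic diol should survive; the two hydroxyls only consume hydride.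

Compound list
1 | geraniol, (2E)-3,7-dimethylocta-2,6-dien-1-ol | CC(C)=CCC/C(C)=C/CO | starting material
2 | [(2S,3S)-3-methyl-3-(4-methylpent-3-en-1-yl)oxiran-2-yl]methanol | CC(C)=CCC[C@]1(C)O[C@H]1CO | intermediate
3 | 4-methoxybenzyl chloride | COc1ccc(CCl)cc1 | starting material
4 | (2S,3S)-3-{[(4-methoxybenzyl)oxy]methyl}-2-methyl-2-(4-methylpent-3-en-1-yl)oxirane | CC(C)=CCC[C@]1(C)O[C@H]1COCc2ccc(OC)cc2 | intermediate
5 | (2S,3R)-1-[(4-methoxybenzyl)oxy]-3,7-dimethyloct-6-ene-2,3-diol | CC(C)=CCC[C@@](C)(O)[C@@H](O)COCc1ccc(OC)cc1 | intermediate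
6 | (3R)-3-hydroxy-1-[(4-methoxybenzyl)oxy]-3,7-dimethyloct-6-en-2-one | CC(C)=CCC[C@@](C)(O)C(=O)COCc1ccc(OC)cc1 | intermediate
7 | (3R)-1-[(4-methoxybenzyl)oxy]-3,7-dimethyl-3-[(triethylsilyl)oxy]oct-6-en-2-one | CC(C)=CCC[C@@](C(=O)COCc1ccc(OC)cc1)(C)O[Si](CC)(CC)CC | intermediate
8 | (1S,2R)-1-{[(4-methoxybenzyl)oxy]methyl}-2,6,6-trimethyl-2-[(triethylsilyl)oxy]cyclohexan-1-ol | COc2ccc(COC[C@@]1(O)C(C)(C)CCC[C@@]1(C)O[Si](CC)(CC)CC)cc2 | intermediate
9 | (1S,2R)-1-(hydroxymethyl)-2,6,6-trimethyl-2-[(triethylsilyl)oxy]cyclohexan-1-ol | OC[C@@]1(O)C(C)(C)CCC[C@@]1(C)O[Si](CC)(CC)CC | intermediate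
10 | (1R,2R)-1-hydroxy-2,6,6-trimethyl-2-[(triethylsilyl)oxy]cyclohexane-1-carbaldehyde | O=C[C@@]1(O)C(C)(C)CCC[C@@]1(C)O[Si](CC)(CC)CC | intermediate
11 | ethyl (2E)-4-(diethoxyphosphoryl)-3-methylbut-2-enoate | CCOC(=O)/C=C(\C)CP(=O)(OCC)OCC | starting material
12 | ethyl (2E,4E)-5-{(1R,2R)-1-hydroxy-2,6,6-trimethyl-2-[(triethylsilyl)oxy]cyclohexyl}-3-methylpenta-2,4-dienoate | CCOC(=O)/C=C(C)/C=C/[C@@]1(O)C(C)(C)CCC[C@@]1(C)O[Si](CC)(CC)CC | intermediate
13 | (2E,4E)-5-{(1R,2R)-1-hydroxy-2,6,6-trimethyl-2-[(triethylsilyl)oxy]cyclohexyl}-3-methylpenta-2,4-dien-1-ol | OC/C=C(C)/C=C/[C@@]1(O)C(C)(C)CCC[C@@]1(C)O[Si](CC)(CC)CC | intermediate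
14 | (1R,2R)-1-[(1E,3E)-5-bromo-3-methylpenta-1,3-dien-1-yl]-2,6,6-trimethyl-2-[(triethylsilyl)oxy]cyclohexan-1-ol (allylic bromide, not isolated) | BrC/C=C(C)/C=C/[C@@]1(O)C(C)(C)CCC[C@@]1(C)O[Si](CC)(CC)CC | intermediate
15 | [(2E,4E)-5-{(1R,2R)-1-hydroxy-2,6,6-trimethyl-2-[(triethylsilyl)oxy]cyclohexyl}-3-methylpenta-2,4-dien-1-yl]triphenylphosphonium bromide | c1ccccc1[P+](c1ccccc1)(c1ccccc1)C/C=C(C)/C=C/[C@@]2(O)C(C)(C)CCC[C@@]2(C)O[Si](CC)(CC)CC.[Br-] | intermediate
16 | (2E,4E,6E)-2,7-dimethylocta-2,4,6-trienedial | O=C/C(C)=C/C=C/C=C(C)/C=O | starting material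
17 | N-methoxy-N-methyl-2-(triphenyl-λ5-phosphanylidene)acetamide | CON(C)C(=O)C=P(c1ccccc1)(c1ccccc1)c1ccccc1 | starting material
18 | (2E,4E,6E,8E)-N-methoxy-N,4,9-trimethyl-10-oxodeca-2,4,6,8-tetraenamide | CON(C)C(=O)/C=C/C(C)=C/C=C/C=C(C)/C=O | intermediate
19 | (2E,4E,6E,8E,10E,12E,14E)-15-{(1R,2R)-1-hydroxy-2,6,6-trimethyl-2-[(triethylsilyl)oxy]cyclohexyl}-N-methoxy-N,4,9,13-trimethylpentadeca-2,4,6,8,10,12,14-heptaenamide | CON(C)C(=O)/C=C/C(C)=C/C=C/C=C(C)/C=C/C=C(C)/C=C/[C@@]1(O)C(C)(C)CCC[C@@]1(C)O[Si](CC)(CC)CC | intermediate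
20 | (2E,4E,6E,8E,10E,12E,14E)-15-[(1R,2R)-1,2-dihydroxy-2,6,6-trimethylcyclohexyl]-N-methoxy-N,4,9,13-trimethylpentadeca-2,4,6,8,10,12,14-heptaenamide | CON(C)C(=O)/C=C/C(C)=C/C=C/C=C(C)/C=C/C=C(C)/C=C/[C@@]1(O)C(C)(C)CCC[C@@]1(C)O | intermediate
21 | (2E,4E,6E,8E,10E,12E,14E)-15-[(1R,2R)-1,2-dihydroxy-2,6,6-trimethylcyclohexyl]-4,9,13-trimethylpentadeca-2,4,6,8,10,12,14-heptaenal, i.e. (5R,6R)-5,6-dihydroxy-5,6-dihydro-10'-apo-β-caroten-10'-al | CC(/C=C/C=O)=C\C=C\C=C(C)\C=C\C=C(C)\C=C\[C@@]1(O)C(C)(C)CCC[C@@]1(C)O | target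

Total step count: 15. Longest linear sequence: 14 steps (steps 1–11, then 13–15); step 12 prepares the C12 coupling partner.

Steps most likely to fail

Step 6. The tertiary radical may be quenched by a second hydrogen-atom transfer before it reaches the crowded carbonyl carbon. The alkoxy radical may fragment, back to the C1 radical or toward an oxygen-stabilised C5 radical, before divalent iron reduces it. The choice between the two faces of the ketone may also be poor. The fallback sets out from 7 and comes back at 8. Buffered mCPBA epoxidation of the trisubstituted alkene (CH2Cl2, NaHCO3, 0 °C) should give the epoxy ketone F1, either epimer of which serves. Cp2TiCl, a trivalent titanium reagent made from Cp2TiCl2 and Zn in THF, should open the epoxide homolytically to the same tertiary C1 radical while binding the ketone. The 6-exo addition is thereby assisted and the alkoxy radical is captured at once as a titanium alkoxide, giving the cyclised diol F2 with an extra secondary hydroxyl at C2. That hydroxyl is removed by Barton–McCombie deoxygenation through the phenyl thionocarbonate F3 (PhOC(S)Cl, pyridine, DMAP; then Bu3SnH, AIBN, toluene, 80 °C), which leads to 8.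

Step 9. Addition of the delocalised phosphonate anion to the doubly neopentyl aldehyde may be slow, leaving time for base-induced acyloin-type ring expansion of the α-hydroxy aldehyde, and control of the C9=C10 geometry may be incomplete. The fallback sets out from 10 and comes back at 12, building the chain with two small reagents. A Wittig reaction with 1-(triphenyl-λ5-phosphanylidene)propan-2-one under neutral conditions (toluene, 80 °C) should give the E-enone F4. A Horner–Wadsworth–Emmons reaction of this methyl ketone with triethyl phosphonoacetate (NaH, THF, 0 °C → reflux) should then give 12 after separation from its 9Z isomer.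

Step 11. The dienyl bromide may ionise, after which the neighbouring tertiary allylic hydroxyl can capture the cation or trigger a 1,2-shift or elimination; the phosphine may also attack at C9 with allylic transposition. The fallback sets out from 13 and comes back at 19, replacing the phosphonium salt by a sulfone made without any cationic intermediate. A Mitsunobu reaction of 13 with 1-phenyl-1H-tetrazole-5-thiol (PPh3, DIAD, THF, 0 °C) should give the sulfide F5. Oxidation with H2O2 and (NH4)6Mo7O24 in EtOH (0 °C → rt) should give the sulfone F6. Julia–Kocienski olefination of F6 with aldehyde 18 (KN(SiMe3)2, THF, −78 °C → rt) should then give 19, with thermal equilibration of any 11Z isomer as in step 13.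

Further compounds
F1 | step 6 | (3R)-5-(3,3-dimethyloxiran-2-yl)-1-[(4-methoxybenzyl)oxy]-3-methyl-3-[(triethylsilyl)oxy]pentan-2-one (epoxy ketone, both oxirane epimers) | CC1(C)OC1CC[C@@](C(=O)COCc2ccc(OC)cc2)(C)O[Si](CC)(CC)CC
F2 | step 6 | (1S,6R)-1-{[(4-methoxybenzyl)oxy]methyl}-2,2,6-trimethyl-6-[(triethylsilyl)oxy]cyclohexane-1,3-diol (cyclised diol, epimers at C3) | COc1ccc(COC[C@@]2(O)C(C)(C)C(O)CC[C@@]2(C)O[Si](CC)(CC)CC)cc1
F3 | step 6 | O-[(3S,4R)-3-hydroxy-3-{[(4-methoxybenzyl)oxy]methyl}-2,2,4-trimethyl-4-[(triethylsilyl)oxy]cyclohexyl] O-phenyl carbonothioate (phenyl thionocarbonate) | COc1ccc(COC[C@@]2(O)C(C)(C)C(OC(=S)Oc3ccccc3)CC[C@@]2(C)O[Si](CC)(CC)CC)cc1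
F4 | step 9 | (3E)-4-{(1R,2R)-1-hydroxy-2,6,6-trimethyl-2-[(triethylsilyl)oxy]cyclohexyl}but-3-en-2-one (E-enone) | CC(=O)/C=C/[C@@]1(O)C(C)(C)CCC[C@@]1(C)O[Si](CC)(CC)CC
F5 | step 11 | 5-{[(2E,4E)-5-{(1R,2R)-1-hydroxy-2,6,6-trimethyl-2-[(triethylsilyl)oxy]cyclohexyl}-3-methylpenta-2,4-dien-1-yl]sulfanyl}-1-phenyl-1H-tetrazole (sulfide) | c1ccccc1-n2nnnc2SC/C=C(C)/C=C/[C@@]3(O)C(C)(C)CCC[C@@]3(C)O[Si](CC)(CC)CC
F6 | step 11 | 5-{[(2E,4E)-5-{(1R,2R)-1-hydroxy-2,6,6-trimethyl-2-[(triethylsilyl)oxy]cyclohexyl}-3-methylpenta-2,4-dien-1-yl]sulfonyl}-1-phenyl-1H-tetrazole (sulfone) | c1ccccc1-n2nnnc2S(=O)(=O)C/C=C(C)/C=C/[C@@]3(O)C(C)(C)CCC[C@@]3(C)O[Si](CC)(CC)CC
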